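The two methyl carbons of sauriol B, C9 and C9′, are one-carbon branches on the adjacent methines C8 and C8′ that join ring A (syringyl) to ring B (5-methoxycatechol). Disconnecting the C8–C9 and C8′–C9′ bonds, and reading ring B as a syringyl ring that has lost one methyl, leads back to a C2-symmetric (E)-1,4-diarylbut-2-ene. In a single flask, (nbd)Rh(acac)/QUINAP-catalysed syn-diboration of that alkene sets C8 and C8′ (both R), and two chloromethyllithium insertions into the new C–B bonds attach C9 and C9′ with retention. The precursor is the O-benzylated self-metathesis dimer of 4-allyl-2,6-dimethoxyphenol, with no free O–H and a geometrically pure E double bond.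

Key step: step 3

Assumption: (S)-QUINAP is taken to be the ligand enantiomer that gives the 2R,3R bis(boronate) 7 (lignan numbering C7–C9 and C7′–C9′ for the two side chains); should diol 9 prove to be 2S,3S, (R)-QUINAP is used and nothing else changes.

Step 1
Reactants: 1 4-allyl-2,6-dimethoxyphenol; 2 benzyl bromide
Product: 3 5-allyl-2-(benzyloxy)-1,3-dimethoxybenzene
Conditions: BnBr (1.1 equiv), K2CO3 (2 equiv), DMF, 60 °C
Reagents that add atoms: none
Why: Williamson ether synthesis, in which the phenoxide of 1, although flanked by two methoxy groups, should be alkylated cleanly by the reactive benzylic bromide, while carbonate is too weak a base to move the allyl double bond into conjugation.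

Step 2
Reactants: 3 5-allyl-2-(benzyloxy)-1,3-dimethoxybenzene (two molecules)
Product: 4 (E)-1,4-bis[4-(benzyloxy)-3,5-dimethoxyphenyl]but-2-ene
Conditions: second-generation Grubbs catalyst (H2IMes)(PCy3)Cl2Ru=CHPh (2 mol%), 1,4-benzoquinone (10 mol%), CH2Cl2, 40 °C, argon purge; recrystallisation (EtOH/EtOAc) to the pure E isomer
Reagents that add atoms: none
Why: Olefin self-metathesis of a terminal allylarene is driven by loss of ethylene and, being reversible, should settle mainly on the more stable E isomer, which the symmetrical solid allows to be purified by recrystallisation, while benzoquinone intercepts the ruthenium hydrides that would shift the double bond toward the ring.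

Step 3
Reactants: 4 (E)-1,4-bis[4-(benzyloxy)-3,5-dimethoxyphenyl]but-2-ene; 5 bis(catecholato)diboron; 6 bromochloromethane (two molecules)
Product: 8 (2R,3R)-2,3-bis[4-(benzyloxy)-3,5-dimethoxybenzyl]butane-1,4-diyl bis(catecholboronate), via vicinal bis(catecholboronate) 7 (not isolated)
Conditions: (nbd)Rh(acac) (5 mol%), (S)-QUINAP (5 mol%), 5 (1.1 equiv), THF, rt; then 6 (3.0 equiv), n-BuLi (2.8 equiv), −78 °C to rt; filtered and concentrated under argon, crude 8 used directly
Reagents that add atoms: none
Why: This is a rhodium-catalysed enantioselective alkene diboration followed by a twofold Matteson-type homologation: the B–B bond of 5 adds oxidatively to the rhodium–QUINAP complex, the alkene inserts into a Rh–B bond and C–B reductive elimination places both borons on the same face, giving 7. Chloromethyllithium, made in the flask from 6 and n-BuLi, then binds to each Lewis-acidic catecholboronate, and the secondary carbon migrates from boron to the CH2 carbon with loss of chloride and retention of configuration, which forms the C8–C9 and C8′–C9′ bonds. No ring is closed. C8 and C8′ are set in the diboration, where the P,N ligand selects the alkene face, and their like relationship follows from syn addition to an E-alkene; the 1,2-shifts pass both centres on unchanged. The step needs enantioface selectivity and suppression of rhodium-hydride migration of the double bond toward the styrene position; the substrate contributes two identical alkene termini (no regiochemical question), geometric purity (any Z isomer would give the meso product) and the absence of free O–H groups.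

Step 4
Reactants: 8 (2R,3R)-2,3-bis[4-(benzyloxy)-3,5-dimethoxybenzyl]butane-1,4-diyl bis(catecholboronate)
Product: 9 (2R,3R)-2,3-bis[4-(benzyloxy)-3,5-dimethoxybenzyl]butane-1,4-diol
Conditions: 3 M NaOH, 30% H2O2, THF, 0 °C to rt; catechol removed by basic wash, 9 recrystallised
Reagents that add atoms: hydrogen peroxide, OO
Why: Oxidation of alkylboronates by alkaline hydrogen peroxide proceeds by 1,2-shift of the primary CH2 carbon from boron to oxygen, so C8 and C8′ are not touched, the aryl ethers are inert, and recrystallisation of 9 should allow the stereochemical purity to be raised.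

Step 5
Reactants: 9 (2R,3R)-2,3-bis[4-(benzyloxy)-3,5-dimethoxybenzyl]butane-1,4-diol
Product: 10 (2R,3R)-2,3-bis[4-(benzyloxy)-3,5-dimethoxybenzyl]butane-1,4-diyl dimethanesulfonate
Conditions: MsCl (2.5 equiv), Et3N (3 equiv), CH2Cl2, 0 °C; used promptly
Reagents that add atoms: methanesulfonyl chloride, CS(=O)(=O)Cl
Why: Sulfonylation of both primary alcohols through the sulfene is fast at 0 °C with excess reagent, so the monomesylate should not persist long enough to close to the tetrahydrofuran, and no stereocentre takes part.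

Step 6
Reactants: 10 (2R,3R)-2,3-bis[4-(benzyloxy)-3,5-dimethoxybenzyl]butane-1,4-diyl dimethanesulfonate
Product: 11 (2R,3R)-1,4-bis[4-(benzyloxy)-3,5-dimethoxyphenyl]-2,3-dimethylbutane
Conditions: LiBHEt3 (4 equiv), THF, 0 °C to rt
Reagents that add atoms: none
Why: SN2 displacement of a primary sulfonate by hydride (Super-Hydride reduction) turns each CH2OMs into a methyl group, attack at carbon being favoured over attack at sulfur with this reagent even at β-branched primary centres, while aryl ethers and the two methines are unaffected at this temperature.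

Step 7
Reactants: 11 (2R,3R)-1,4-bis[4-(benzyloxy)-3,5-dimethoxyphenyl]-2,3-dimethylbutane
Product: 12 4,4′-[(2R,3R)-2,3-dimethylbutane-1,4-diyl]bis(2,6-dimethoxyphenol)
Conditions: H2 (1 atm), 10% Pd/C, EtOAc/MeOH, rt
Reagents that add atoms: none
Why: Catalytic hydrogenolysis cleaves the two benzylic C–O bonds and leaves the methyl ethers, the arenes and the saturated chain intact.

Step 8
Reactants: 12 4,4′-[(2R,3R)-2,3-dimethylbutane-1,4-diyl]bis(2,6-dimethoxyphenol)
Product: 14 sauriol B (5-[(2R,3R)-4-(4-hydroxy-3,5-dimethoxyphenyl)-2,3-dimethylbutyl]-3-methoxybenzene-1,2-diol), via ortho-quinone 13 (not isolated)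
Conditions: NaIO4 (0.7 equiv), THF/H2O, 0 °C, short contact; then Na2S2O4 (aq), 0 °C; unreacted 12 recovered and recycled
Reagents that add atoms: water, O
Why: Adler-type periodate oxidation of an ortho-methoxyphenol gives the ortho-quinone with loss of methanol and dithionite reduces it to the catechol; because all four methoxy groups of 12 are equivalent a single demethylation can only give 14, and the substoichiometric oxidant is meant to keep oxidation of both rings low.

Compound list
1 | 4-allyl-2,6-dimethoxyphenol | C=CCc1cc(OC)c(O)c(OC)c1 | starting material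
2 | benzyl bromide | BrCc1ccccc1 | starting material
3 | 5-allyl-2-(benzyloxy)-1,3-dimethoxybenzene | C=CCc1cc(OC)c(OCc2ccccc2)c(OC)c1 | intermediate
4 | (E)-1,4-bis[4-(benzyloxy)-3,5-dimethoxyphenyl]but-2-ene | COc1cc(C/C=C/Cc2cc(OC)c(OCc3ccccc3)c(OC)c2)cc(OC)c1OCc1ccccc1 | intermediate
5 | bis(catecholato)diboron | B1(B2Oc3ccccc3O2)Oc2ccccc2O1 | starting material
6 | bromochloromethane | ClCBr | starting material
7 | (2R,3R)-1,4-bis[4-(benzyloxy)-3,5-dimethoxyphenyl]butane-2,3-diyl bis(catecholboronate) | COc1cc(C[C@@H](B2Oc3ccccc3O2)[C@H](B2Oc3ccccc3O2)Cc2cc(OC)c(OCc3ccccc3)c(OC)c2)cc(OC)c1OCc1ccccc1 | intermediate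
8 | (2R,3R)-2,3-bis[4-(benzyloxy)-3,5-dimethoxybenzyl]butane-1,4-diyl bis(catecholboronate) | COc1cc(C[C@@H](CB2Oc3ccccc3O2)[C@H](CB2Oc3ccccc3O2)Cc2cc(OC)c(OCc3ccccc3)c(OC)c2)cc(OC)c1OCc1ccccc1 | intermediate
9 | (2R,3R)-2,3-bis[4-(benzyloxy)-3,5-dimethoxybenzyl]butane-1,4-diol | COc1cc(C[C@@H](CO)[C@H](CO)Cc2cc(OC)c(OCc3ccccc3)c(OC)c2)cc(OC)c1OCc1ccccc1 | intermediate
10 | (2R,3R)-2,3-bis[4-(benzyloxy)-3,5-dimethoxybenzyl]butane-1,4-diyl dimethanesulfonate | COc1cc(C[C@@H](COS(C)(=O)=O)[C@H](COS(C)(=O)=O)Cc2cc(OC)c(OCc3ccccc3)c(OC)c2)cc(OC)c1OCc1ccccc1 | intermediate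
11 | (2R,3R)-1,4-bis[4-(benzyloxy)-3,5-dimethoxyphenyl]-2,3-dimethylbutane | COc1cc(C[C@@H](C)[C@H](C)Cc2cc(OC)c(OCc3ccccc3)c(OC)c2)cc(OC)c1OCc1ccccc1 | intermediate
12 | 4,4′-[(2R,3R)-2,3-dimethylbutane-1,4-diyl]bis(2,6-dimethoxyphenol) | COc1cc(C[C@@H](C)[C@H](C)Cc2cc(OC)c(O)c(OC)c2)cc(OC)c1O | intermediate
13 | 5-[(2R,3R)-4-(4-hydroxy-3,5-dimethoxyphenyl)-2,3-dimethylbutyl]-3-methoxycyclohexa-3,5-diene-1,2-dione | COC1=CC(C[C@@H](C)[C@H](C)Cc2cc(OC)c(O)c(OC)c2)=CC(=O)C1=O | intermediate
14 | sauriol B, 5-[(2R,3R)-4-(4-hydroxy-3,5-dimethoxyphenyl)-2,3-dimethylbutyl]-3-methoxybenzene-1,2-diol | COc1cc(C[C@@H](C)[C@H](C)Cc2cc(OC)c(O)c(OC)c2)cc(O)c1O | target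

Total step count: 8. Longest linear sequence: 8 steps (1 to 14).

Steps most likely to fail

Step 3. What may go wrong: rhodium hydride formed by β-hydride elimination can move the double bond toward an aryl ring or erode face selectivity, and the second carbenoid insertion next to an already homologated boron may stall, so the like bis-homologated product would come with poor enantiomeric purity or as a mixture. The fallback sets out from 3 and rejoins the route at 9; it makes the two stereocentres by auxiliary-controlled oxidative enolate dimerisation instead. Hydroboration–oxidation of 3 (9-BBN, THF; NaOH, H2O2) should give 3-[4-(benzyloxy)-3,5-dimethoxyphenyl]propan-1-ol F1. Oxidation (TEMPO, PhI(OAc)2, MeCN/H2O) gives 3-[4-(benzyloxy)-3,5-dimethoxyphenyl]propanoic acid F2. Activation as the pivaloyl mixed anhydride (PivCl, Et3N, THF) and acylation of (S)-4-benzyloxazolidin-2-one (LiCl) gives (S)-4-benzyl-3-{3-[4-(benzyloxy)-3,5-dimethoxyphenyl]propanoyl}oxazolidin-2-one F3. Its lithium enolate (LiN(iPr)2, THF, −78 °C) is dimerised with TiCl4 as one-electron oxidant, each enolate reacting on the face away from the benzyl group of its auxiliary, to the (2R,3R)-2,3-bis[4-(benzyloxy)-3,5-dimethoxybenzyl]succinyl bis(oxazolidinone) F4. LiBH4 (THF/MeOH, 0 °C) then releases diol 9.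

Step 8. What may go wrong: the first oxidation does not deactivate the second ring, so oxidation of both rings in one molecule competes at any useful conversion, and the ortho-quinone can tautomerise to a quinone methide at C7 and oligomerise before it is reduced. The fallback sets out from 11 and rejoins the route at 14; it differentiates the rings before any oxidant is used. Hydrogenolysis of 11 is interrupted near half conversion (H2, Pd/C, EtOAc) to give 4-{(2R,3R)-4-[4-(benzyloxy)-3,5-dimethoxyphenyl]-2,3-dimethylbutyl}-2,6-dimethoxyphenol F5, which its single free hydroxyl should separate easily from 11 (resubmitted) and 12 (re-benzylated with 2). Only the free ring of F5 can be oxidised, so NaIO4 in excess should give 5-{(2R,3R)-4-[4-(benzyloxy)-3,5-dimethoxyphenyl]-2,3-dimethylbutyl}-3-methoxycyclohexa-3,5-diene-1,2-dione F6. Na2S2O4 reduces it to 5-{(2R,3R)-4-[4-(benzyloxy)-3,5-dimethoxyphenyl]-2,3-dimethylbutyl}-3-methoxybenzene-1,2-diol F7, and a final hydrogenolysis (H2, Pd/C) gives 14.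

Step 2. What may go wrong: equilibration leaves a share of Z isomer that recrystallisation fails to remove (it would end up in the meso series in step 3), and ruthenium-hydride migration of the double bond gives chain-shortened stilbene-type and 1,3-diarylpropene by-products. The fallback sets out from 2 and rejoins the route at 4; it takes the E geometry from a stereodefined reagent. Commercial 4-hydroxy-3,5-dimethoxybenzaldehyde is benzylated with 2 (K2CO3, DMF) to 4-(benzyloxy)-3,5-dimethoxybenzaldehyde F8, reduced (NaBH4, MeOH) to [4-(benzyloxy)-3,5-dimethoxyphenyl]methanol F9 and converted (SOCl2, CH2Cl2, 0 °C) into 2-(benzyloxy)-5-(chloromethyl)-1,3-dimethoxybenzene F10. A twofold Suzuki–Miyaura coupling of F10 with commercial (E)-1,2-bis(4,4,5,5-tetramethyl-1,3,2-dioxaborolan-2-yl)ethene (Pd(dppf)Cl2, K3PO4, THF/H2O, 60 °C) should then give 4 with retention of the alkene geometry.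

Further compounds
F1 | step 3 | 3-[4-(benzyloxy)-3,5-dimethoxyphenyl]propan-1-ol | OCCCc1cc(OC)c(OCc2ccccc2)c(OC)c1
F2 | step 3 | 3-[4-(benzyloxy)-3,5-dimethoxyphenyl]propanoic acid | OC(=O)CCc1cc(OC)c(OCc2ccccc2)c(OC)c1
F3 | step 3 | (S)-4-benzyl-3-{3-[4-(benzyloxy)-3,5-dimethoxyphenyl]propanoyl}oxazolidin-2-one | O=C(CCc1cc(OC)c(OCc2ccccc2)c(OC)c1)N1[C@@H](Cc2ccccc2)COC1=O
F4 | step 3 | (2R,3R)-2,3-bis[4-(benzyloxy)-3,5-dimethoxybenzyl]succinyl bis[(S)-4-benzyloxazolidin-2-one] | O=C([C@H](Cc1cc(OC)c(OCc2ccccc2)c(OC)c1)[C@@H](Cc1cc(OC)c(OCc2ccccc2)c(OC)c1)C(=O)N1[C@@H](Cc2ccccc2)COC1=O)N1[C@@H](Cc2ccccc2)COC1=O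
F5 | step 8 | 4-{(2R,3R)-4-[4-(benzyloxy)-3,5-dimethoxyphenyl]-2,3-dimethylbutyl}-2,6-dimethoxyphenol | COc1cc(C[C@@H](C)[C@H](C)Cc2cc(OC)c(OCc3ccccc3)c(OC)c2)cc(OC)c1O
F6 | step 8 | 5-{(2R,3R)-4-[4-(benzyloxy)-3,5-dimethoxyphenyl]-2,3-dimethylbutyl}-3-methoxycyclohexa-3,5-diene-1,2-dione | COC1=CC(C[C@@H](C)[C@H](C)Cc2cc(OC)c(OCc3ccccc3)c(OC)c2)=CC(=O)C1=O
F7 | step 8 | 5-{(2R,3R)-4-[4-(benzyloxy)-3,5-dimethoxyphenyl]-2,3-dimethylbutyl}-3-methoxybenzene-1,2-diol | COc1cc(C[C@@H](C)[C@H](C)Cc2cc(OC)c(OCc3ccccc3)c(OC)c2)cc(O)c1O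
F8 | step 2 | 4-(benzyloxy)-3,5-dimethoxybenzaldehyde | COc1cc(C=O)cc(OC)c1OCc1ccccc1
F9 | step 2 | [4-(benzyloxy)-3,5-dimethoxyphenyl]methanol | COc1cc(CO)cc(OC)c1OCc1ccccc1
F10 | step 2 | 2-(benzyloxy)-5-(chloromethyl)-1,3-dimethoxybenzene | COc1cc(CCl)cc(OC)c1OCc1ccccc1
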